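The target is read as a masked hydroquinone: the C2 ketone and the C5 carbinol sit para across C3=C4 of the six-membered ring, with C7 on C1. Everything rests on cleaving the C1–O and C6–O bonds back to an oxirane on C1=C6 of a cyclohexa-2,5-dienol. The key step exploits the C5 hydroxyl, allylic to C1=C6 within the ring, to steer a vanadium-bound peroxide onto its own face, setting C1 and fixing the face opposite to which benzoate later enters C6. Its precursor is the (S)-C5 dienol with a C2 dimethyl ketal, free C7 hydroxyl and a spectator iodine on C4 that makes the preceding ketone reduction enantioselective and silences C3=C4.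

Key step: step 5

Remark: atom labels follow the target ring (C1 quaternary carbinol, C2 ketone, C3=C4, C5 carbinol, C6 benzoyloxy carbon, C7 the exocyclic CH2); 5-hydroxy-2-methoxybenzaldehyde is assumed to be a catalogue chemical.
Remark: C5 and C7 stand trans across C1=C6, so one vanadium centre cannot hold both hydroxyls at once; facial control is therefore credited to the C5 alkoxide alone.
Remark: dearomatising a para-methoxyphenol, instead of half-hydrolysing a quinone bis-ketal, fixes which carbon becomes the ketone (C5) and which the ketal (C2); the C4 iodine gives the ketone reduction a steric handle with firm precedent.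

Step 1
Reactants: 1 5-hydroxy-2-methoxybenzaldehyde
Product: 2 3-(hydroxymethyl)-4-methoxyphenol
Conditions: NaBH4, EtOH, 0 °C
Reagents that add atoms: none
Why: Chemoselective borohydride reduction of the aryl aldehyde to the benzylic alcohol, which creates no stereocentre and leaves the phenol and the methyl ether untouched.

Step 2
Reactants: 2 3-(hydroxymethyl)-4-methoxyphenol; 3 methanol
Product: 4 3-(hydroxymethyl)-4,4-dimethoxycyclohexa-2,5-dien-1-one
Conditions: PhI(OAc)2, MeOH, 0 °C; aq. NaHCO3 work-up
Reagents that add atoms: methanol CO
Why: Oxidative dearomatisation of a para-methoxyphenol by a trivalent iodine reagent, in which methanol adds to the carbon that already bears OMe, so that the phenol carbon (C5) must become the ketone and the anisole carbon (C2) the dimethyl ketal, with no regiochemical ambiguity and no stereocentre formed.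

Step 3
Reactants: 4 3-(hydroxymethyl)-4,4-dimethoxycyclohexa-2,5-dien-1-one; 5 iodine
Product: 6 5-(hydroxymethyl)-2-iodo-4,4-dimethoxycyclohexa-2,5-dien-1-one
Conditions: I2, K2CO3, DMAP (cat.), THF/H2O (1:1), rt
Reagents that add atoms: iodine II
Why: Amine-catalysed α-iodination of an enone (Baylis–Hillman-type conjugate addition of DMAP, iodination of the enolate, elimination) requires an unsubstituted β-carbon, so only the C3=C4 enone reacts and iodine enters C4, while the C1=C6 enone with its fully substituted β-carbon is left alone.

Step 4
Reactants: 6 5-(hydroxymethyl)-2-iodo-4,4-dimethoxycyclohexa-2,5-dien-1-one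
Product: 7 (1S)-5-(hydroxymethyl)-2-iodo-4,4-dimethoxycyclohexa-2,5-dien-1-ol
Conditions: (R)-2-methyl-CBS-oxazaborolidine (cat.), BH3·SMe2, THF, −20 °C; MeOH quench, aq. NaHCO3
Reagents that add atoms: none
Why: Corey–Bakshi–Shibata reduction of an α-iodoenone, in which the iodovinyl C4 flank acts as the large group and the C6 vinyl flank as the small one, so that the (R)-catalyst should deliver hydride to the ketone face that gives the (1S) carbinol (C5, the configuration called R once iodine is removed), the free C7 hydroxyl only consuming borane as a borate that is cleaved on work-up.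

Step 5
Reactants: 7 (1S)-5-(hydroxymethyl)-2-iodo-4,4-dimethoxycyclohexa-2,5-dien-1-ol; 8 tert-butyl hydroperoxide
Product: 9 (1R,2S,6R)-6-(hydroxymethyl)-3-iodo-5,5-dimethoxy-7-oxabicyclo[4.1.0]hept-3-en-2-ol (oxirane on C1–C6, cis to the C5 hydroxyl)
Conditions: VO(acac)2 (cat.), t-BuOOH (anhydrous, in decane), CH2Cl2, 0 °C to rt
Reagents that add atoms: tert-butyl hydroperoxide CC(C)(C)OO
Why: VO(acac)2 is oxidised by the hydroperoxide to a pentavalent vanadium alkoxide of the C5 hydroxyl that carries an η2-alkylperoxide, and this tethered peroxide hands its distal oxygen to C1=C6 in one concerted, suprafacial transfer. The closest known reaction type is the hydroxyl-directed, vanadium-catalysed epoxidation of cyclic allylic alcohols, established for cyclohex-2-enols and cyclohexa-2,5-dienols. The oxirane closes by [2+1] oxygen-atom transfer with both C–O bonds formed on one face, so the ring fusion is necessarily cis. The C5 stereocentre controls both new centres, because the V–O–C5 tether reaches only the face on which the C5 oxygen stands, which should place the oxirane cis to that hydroxyl and so fix C1 and the face from which C6 is later attacked. The step needs chemoselectivity for C1=C6 over C3=C4, secured by the C4 iodine that makes C3=C4 electron-poor and by C1=C6 being trisubstituted and allylic to both hydroxyls; it also needs face selectivity, and since C5 and C7 lie trans across C1=C6 a separate C7-alkoxide pathway that is not tied to one face is the real hazard. Neutral, cold conditions should protect the acid-labile dienol ketal from aromatisation and limit oxidation of the doubly allylic carbinol.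

Step 6
Reactants: 9 (1R,2S,6R)-6-(hydroxymethyl)-3-iodo-5,5-dimethoxy-7-oxabicyclo[4.1.0]hept-3-en-2-ol
Product: 10 (1R,2R,6R)-6-(hydroxymethyl)-5,5-dimethoxy-7-oxabicyclo[4.1.0]hept-3-en-2-ol
Conditions: Bu3SnH, Pd(PPh3)4 (cat.), THF, rt
Reagents that add atoms: none
Why: Palladium-catalysed hydrogenolysis of a vinyl iodide by a tin hydride (oxidative addition to zerovalent palladium, Sn–H transmetalation, reductive elimination) exchanges iodine for hydrogen under neutral conditions, and the oxirane, which is not allylic to C3=C4, the ketal and all three stereocentres should stay untouched.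

Step 7
Reactants: 10 (1R,2R,6R)-6-(hydroxymethyl)-5,5-dimethoxy-7-oxabicyclo[4.1.0]hept-3-en-2-ol; 11 benzoic acid
Product: 12 (1S,2R,6R)-2,6-dihydroxy-2-(hydroxymethyl)-3,3-dimethoxycyclohex-4-en-1-yl benzoate
Conditions: PhCO2H, Ti(OiPr)4, CH2Cl2, rt; aq. potassium sodium tartrate work-up
Reagents that add atoms: benzoic acid OC(=O)c1ccccc1
Why: Titanium-mediated opening of a 2,3-epoxy alcohol by a carboxylic acid, selective for the carbon distal to the bound alkoxide: with C7–O and the oxirane oxygen on titanium, benzoate attacks the secondary C6 in SN2 fashion from the face opposite the oxygen (inversion at C6, benzoate trans to both hydroxyls), whereas the quaternary C1, shielded by the C2 ketal and electronically deactivated by its three β-oxygens, keeps its C–O bond as the tertiary hydroxyl.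

Step 8
Reactants: 12 (1S,2R,6R)-2,6-dihydroxy-2-(hydroxymethyl)-3,3-dimethoxycyclohex-4-en-1-yl benzoate; 13 benzoyl chloride
Product: 14 [(1R,2S,3R)-2-(benzoyloxy)-1,3-dihydroxy-6,6-dimethoxycyclohex-4-en-1-yl]methyl benzoate
Conditions: BzCl (1 equiv), pyridine, CH2Cl2, −30 to 0 °C
Reagents that add atoms: benzoyl chloride O=C(Cl)c1ccccc1
Why: Kinetically controlled acylation of the primary C7 hydroxyl by an acid chloride, run cold with one equivalent, should outpace reaction at the secondary allylic C5 hydroxyl beside the C6 benzoate and at the tertiary C1 hydroxyl, and the weak base keeps benzoyl migration slow.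

Step 9
Reactants: 14 [(1R,2S,3R)-2-(benzoyloxy)-1,3-dihydroxy-6,6-dimethoxycyclohex-4-en-1-yl]methyl benzoate; 15 water
Product: 16 [(1R,2S,3R)-2-(benzoyloxy)-1,3-dihydroxy-6-oxocyclohex-4-en-1-yl]methyl benzoate
Conditions: TFA, H2O, CH2Cl2, 0 °C
Reagents that add atoms: water O
Why: Acid-catalysed ketal hydrolysis through the oxocarbenium ion at C2 that is stabilised by the C3=C4 vinyl group unmasks the enone, the benzoates and the C5 allylic alcohol tolerating brief cold aqueous acid and no stereocentre being epimerisable because C1 is quaternary.

Compound list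
1 | 5-hydroxy-2-methoxybenzaldehyde | COc1ccc(O)cc1C=O | starting material
2 | 3-(hydroxymethyl)-4-methoxyphenol | COc1ccc(O)cc1CO | intermediate
3 | methanol | CO | starting material
4 | 3-(hydroxymethyl)-4,4-dimethoxycyclohexa-2,5-dien-1-one | OCC1=CC(=O)C=CC1(OC)OC | intermediate
5 | iodine | II | starting material
6 | 5-(hydroxymethyl)-2-iodo-4,4-dimethoxycyclohexa-2,5-dien-1-one | OCC1=CC(=O)C(I)=CC1(OC)OC | intermediate
7 | (1S)-5-(hydroxymethyl)-2-iodo-4,4-dimethoxycyclohexa-2,5-dien-1-ol | OCC1=C[C@H](O)C(I)=CC1(OC)OC | intermediate
8 | tert-butyl hydroperoxide | CC(C)(C)OO | starting material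
9 | (1R,2S,6R)-6-(hydroxymethyl)-3-iodo-5,5-dimethoxy-7-oxabicyclo[4.1.0]hept-3-en-2-ol | OC[C@@]12O[C@@H]1[C@H](O)C(I)=CC2(OC)OC | intermediate
10 | (1R,2R,6R)-6-(hydroxymethyl)-5,5-dimethoxy-7-oxabicyclo[4.1.0]hept-3-en-2-ol | OC[C@@]12O[C@@H]1[C@H](O)C=CC2(OC)OC | intermediate
11 | benzoic acid | OC(=O)c1ccccc1 | starting material
12 | (1S,2R,6R)-2,6-dihydroxy-2-(hydroxymethyl)-3,3-dimethoxycyclohex-4-en-1-yl benzoate | OC[C@]1(O)C(OC)(OC)C=C[C@@H](O)[C@@H]1OC(=O)c1ccccc1 | intermediate
13 | benzoyl chloride | O=C(Cl)c1ccccc1 | starting material
14 | [(1R,2S,3R)-2-(benzoyloxy)-1,3-dihydroxy-6,6-dimethoxycyclohex-4-en-1-yl]methyl benzoate | O=C(OC[C@]1(O)C(OC)(OC)C=C[C@@H](O)[C@@H]1OC(=O)c1ccccc1)c1ccccc1 | intermediate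
15 | water | O | starting material
16 | [(1R,2S,3R)-2-(benzoyloxy)-1,3-dihydroxy-6-oxocyclohex-4-en-1-yl]methyl benzoate | O=C(OC[C@]1(O)C(=O)C=C[C@@H](O)[C@@H]1OC(=O)c1ccccc1)c1ccccc1 | target

Total step count: 9
Longest linear sequence: 9 steps (1 to 16)

Steps most likely to fail

Step 5. Oxygen may be delivered through a vanadium alkoxide of the C7 hydroxyl from the face remote from C5–OH, eroding facial selectivity. The doubly allylic carbinol may also be oxidised back to the dienone, or the ketal may ionise and the ring aromatise. The fallback removes the second donor. It sets out from 7: the primary hydroxyl is silylated (TBSCl, imidazole, DMF, −20 °C) to give (1S)-5-{[(tert-butyldimethylsilyl)oxy]methyl}-2-iodo-4,4-dimethoxycyclohexa-2,5-dien-1-ol F1. With C5–OH as the only directing group, VO(acac)2 and t-BuOOH should give (1R,2S,6R)-6-{[(tert-butyldimethylsilyl)oxy]methyl}-3-iodo-5,5-dimethoxy-7-oxabicyclo[4.1.0]hept-3-en-2-ol F2, with the iodine still guarding C3=C4. Bu4NF in THF then frees the C7 hydroxyl and the route is rejoined at 9.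

Step 7. The titanium Lewis acid may exchange or ionise the allylic ketal, attack may not be confined to C6, or the new benzoyl group may migrate to the C5 or C7 oxygen within the titanium alkoxide. The fallback abandons chelation control and Lewis acid. It sets out from 10: the primary hydroxyl is benzoylated first (BzCl, pyridine, CH2Cl2, −30 °C) to give [(1R,5R,6R)-5-hydroxy-2,2-dimethoxy-7-oxabicyclo[4.1.0]hept-3-en-1-yl]methyl benzoate F3. The oxirane is then opened by plain SN2 attack of a carboxylate at the less hindered C6 (PhCO2Cs, PhCO2H, DMF, 70 °C), with inversion, and the route is rejoined directly at 14.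

Step 8. Acylation may spill over to the C5 hydroxyl, or the C6 benzoate may migrate under base, so that the primary position is not the only one esterified. The fallback changes the mode of activation. It sets out from 12: a tin-acetal-mediated acylation (Bu2SnO (cat.), BzCl, Et3N, CH2Cl2, 0 °C) engages the C1/C7 1,2-diol as a transient stannylene and transfers benzoyl only to its primary oxygen. It returns to the route at 14 without any new isolated compound.

Further compounds
F1 | step 5 | (1S)-5-{[(tert-butyldimethylsilyl)oxy]methyl}-2-iodo-4,4-dimethoxycyclohexa-2,5-dien-1-ol | CC(C)(C)[Si](C)(C)OCC1=C[C@H](O)C(I)=CC1(OC)OC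
F2 | step 5 | (1R,2S,6R)-6-{[(tert-butyldimethylsilyl)oxy]methyl}-3-iodo-5,5-dimethoxy-7-oxabicyclo[4.1.0]hept-3-en-2-ol | CC(C)(C)[Si](C)(C)OC[C@@]12O[C@@H]1[C@H](O)C(I)=CC2(OC)OC
F3 | step 7 | [(1R,5R,6R)-5-hydroxy-2,2-dimethoxy-7-oxabicyclo[4.1.0]hept-3-en-1-yl]methyl benzoate | O=C(OC[C@@]12O[C@@H]1[C@H](O)C=CC2(OC)OC)c1ccccc1
F0 | step 8 | none | none
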